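Atom labels (methyl carbons unlabelled): C2(CH3)=C3H–C4(=O) is the enone. C5–C6–C7–C8 is the cyclobutane (C5 next to C4, C7 next to C2, C8 quaternary with CH3). C9(O)–C10–C11(O)–C12(CH3)2 is the bridge from C8 to C6.
Enabling feature: C8 sits on C5, the carbon α to the C4 ketone, as one edge of the cyclobutane inside the bicyclo[3.1.1]heptenone C2–C8. Moving C8 back from C5 to C4 gives a norbornene (bridgeheads C4 and C7, one-carbon bridge C8) with a bridgehead C4–OH and a leaving group on C5, which is a semipinacol retron.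
Cuts, in retrosynthetic order: the two ester C–O bonds; C5–C8 (C4–C8 restored); C4–C5 and C6–C7 (intramolecular Diels–Alder); C5=C6 (Henry); C8–CH3; C8–C9 (aldol); C9=C10 (Wittig).
Forward: the C9–C12/C6 chain is made from (S)-pantolactone and joined to 3-methylcyclopent-2-enone. One cycloaddition closes the seven-membered ring and the norbornene, the 1,2-shift contracts ring C4–C5–C6–C7–C8 to the cyclobutane, and acylation ends the route.
Stereochemistry: C11 comes from the chiral pool, C9 from C11 by 1,3-anti induction, and C8 from C9 by chelate-controlled methylation. C4, C6 and C7 follow from C8 through the tether; C5 comes from the E-nitroalkene (N endo) and inversion in the shift.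
The leaving group must be endo. C9 and its silyloxy group roof the exo face of C5, so a C5 ketone would take hydride from the endo face; the endo C–N bond made in the cycloaddition is therefore kept and activated as a diazonium ion.

Key step: step 15

Abbreviations: TBS = tert-butyldimethylsilyl, TES = triethylsilyl, TMS = trimethylsilyl.
Remark: the anomers of 3, the E/Z isomers of 4 and 5, the C8 epimers of 10 and the C6 epimers of 17 are carried on as mixtures, since each of these elements is erased in a later step.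

Step 1
Reactants: 1 (S)-pantolactone
Product: 2 (3S)-3-(TBS-oxy)-4,4-dimethyloxolan-2-one
Conditions: TBSCl, imidazole, DMF, rt
Reagents that add atoms: tert-butyldimethylsilyl chloride, CC(C)(C)[Si](C)(C)Cl
Why: Routine silyl ether protection of the only hydroxyl group, which leaves the chiral-pool stereocentre (later C11) untouched and shields the oxygen from the hydride and ylide to come.

Step 2
Reactants: 2 (3S)-3-(TBS-oxy)-4,4-dimethyloxolan-2-one
Product: 3 (3S)-3-(TBS-oxy)-4,4-dimethyloxolan-2-ol (lactol; both anomers)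
Conditions: i-Bu2AlH, CH2Cl2, −78 °C
Reagents that add atoms: none
Why: Partial lactone reduction stops at the stable aluminium hemiacetal at low temperature and should give the lactol, a masked C10 aldehyde, without touching C11.

Step 3
Reactants: 3 lactol
Product: 4 (3R)-3-(TBS-oxy)-5-methoxy-2,2-dimethylpent-4-en-1-ol (E/Z mixture)
Conditions: MeOCH2PPh3Cl, KOt-Bu, THF, 0 °C; then 3, 0 °C to rt
Reagents that add atoms: (methoxymethyl)triphenylphosphonium chloride, COC[P+](c1ccccc1)(c1ccccc1)c1ccccc1.[Cl-]
Why: Wittig methoxymethylenation of the open hydroxy aldehyde form of the lactol adds C9 and turns C10 into an enol ether CH; a silyl shift to the freed C6 alkoxide would be harmless because both oxygens carry TBS after step 4.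

Step 4
Reactants: 4 enol ether alcohol
Product: 5 (3R)-3,5-bis(TBS-oxy)-1-methoxy-4,4-dimethylpent-1-ene (E/Z mixture)
Conditions: TBSCl, imidazole, DMF, rt
Reagents that add atoms: tert-butyldimethylsilyl chloride, CC(C)(C)[Si](C)(C)Cl
Why: Silyl ether protection of the primary C6 alcohol under non-acidic conditions that leave the enol ether intact.

Step 5
Reactants: 5 bis-silyl enol ether
Product: 6 (3R)-3,5-bis(TBS-oxy)-4,4-dimethylpentanal
Conditions: p-TsOH·H2O (cat.), acetone/H2O, 0 °C
Reagents that add atoms: water, O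
Why: Acid-catalysed enol ether hydrolysis (protonation at C10, hydration at C9, loss of methanol) is much faster than TBS cleavage and completes the one-carbon homologation to the C9 aldehyde.

Step 6
Reactants: 7 3-methylcyclopent-2-en-1-one
Product: 9 1-methyl-3-(TMS-oxy)cyclopenta-1,3-diene (used at once), via lithium enolate 8 (not isolated)
Conditions: LiN(i-Pr)2, THF, −78 °C; then TMSCl, −78 to 0 °C
Reagents that add atoms: chlorotrimethylsilane, C[Si](C)(C)Cl
Why: Kinetic deprotonation of an enone takes the α′ proton (C8–H) and O-silylation traps the cross-conjugated enolate as its silyl enol ether, which is not stored because such cyclopentadienes dimerise and undergo 1,5-H shifts.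

Step 7
Reactants: 6 (3R)-3,5-bis(TBS-oxy)-4,4-dimethylpentanal and 9 1-methyl-3-(TMS-oxy)cyclopenta-1,3-diene
Product: 10 5-[(1R,3R)-3,5-bis(TBS-oxy)-1-hydroxy-4,4-dimethylpentyl]-3-methylcyclopent-2-en-1-one (C8 epimers)
Conditions: BF3·OEt2, CH2Cl2, −78 °C
Reagents that add atoms: none
Why: Mukaiyama aldol addition through an open transition state, in which the BF3-bound β-silyloxy aldehyde adopts the dipole-minimised conformation of the polar 1,3-induction model, so that C8 should attack the face giving the 1,3-anti (9R,11R) array; the C8 epimers do not matter because C8 is planarised in step 8.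

Step 8
Reactants: 10 aldol adduct
Product: 12 (5S)-5-[(1R,3R)-3,5-bis(TBS-oxy)-1-hydroxy-4,4-dimethylpentyl]-3,5-dimethylcyclopent-2-en-1-one, via dilithium alkoxide enolate 11 (not isolated)
Conditions: LiN(i-Pr)2 (2.3 equiv), THF, −78 to −40 °C; then MeI, DMPU, −78 to −20 °C
Reagents that add atoms: iodomethane, CI
Why: Fráter–Seebach-type alkylation, in which the base removes the OH and then the α′ proton, lithium bridges O4 and O9 in a six-membered chelate that holds C10 over one enolate face, and MeI enters from the other face to set quaternary C8 (S) with CH3 anti to O9, a relationship that a closed-chair aldol of the already methylated enolate (ring carbon C7 anti to O9) would not deliver.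

Step 9
Reactants: 12 methylated aldol
Product: 13 (5S)-5-[(1R,3R)-1,3,5-tris(TBS-oxy)-4,4-dimethylpentyl]-3,5-dimethylcyclopent-2-en-1-one
Conditions: TBSOTf, 2,6-lutidine, CH2Cl2, 0 °C
Reagents that add atoms: tert-butyldimethylsilyl triflate, CC(C)(C)[Si](C)(C)OS(=O)(=O)C(F)(F)F
Why: Silyl triflate protection is the standard answer to a hindered secondary alcohol next to a quaternary carbon, and it also removes any retro-aldol pathway.

Step 10
Reactants: 13 tris-silyl ether
Product: 14 (5S)-5-[(1R,3R)-1,3-bis(TBS-oxy)-5-hydroxy-4,4-dimethylpentyl]-3,5-dimethylcyclopent-2-en-1-one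
Conditions: HF·pyridine, pyridine, THF, 0 °C
Reagents that add atoms: none
Why: Sterically governed selective desilylation, since the primary C6 ether is far more accessible than the two secondary ethers, each of which also flanks a quaternary carbon.

Step 11
Reactants: 14 primary alcohol
Product: 15 (5S)-5-[(1R,3R)-1,3-bis(TBS-oxy)-4,4-dimethyl-5-oxopentyl]-3,5-dimethylcyclopent-2-en-1-one
Conditions: Dess–Martin periodinane, CH2Cl2, rt
Reagents that add atoms: none
Why: Dess–Martin oxidation is mild towards enone and silyl ethers, and the C6 aldehyde has no α-hydrogen and therefore cannot enolise or eliminate.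

Step 12
Reactants: 15 C6 aldehyde and 16 nitromethane
Product: 18 (5S)-5-[(1R,3R,5E)-1,3-bis(TBS-oxy)-4,4-dimethyl-6-nitrohex-5-en-1-yl]-3,5-dimethylcyclopent-2-en-1-one, via nitro alcohol 17 (not isolated)
Conditions: MeNO2, KOt-Bu (cat.), THF/t-BuOH, 0 °C; then MsCl, Et3N, CH2Cl2, 0 °C
Reagents that add atoms: nitromethane (16), C[N+](=O)[O-]
Why: Henry addition brings in C5 and mesylation with E1cB elimination should give the more stable E-nitroalkene; the β,β-disubstituted enone is too hindered for nitronate addition, and quaternary C12 excludes deconjugation.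

Step 13
Reactants: 18 E-nitroalkene enone
Product: 20 nitro cycloadduct (4R,5R,6R,7R,8S,9R,11R): norbornene C2(CH3)=C3H–C4(OTES)–C5H(NO2 endo)–C6H–C7H with C8(CH3) as one-carbon bridge and the chain C9H(OTBS)–C10H2–C11H(OTBS)–C12(CH3)2 running from C8 (syn to C5–C6) to the exo position of C6, via silyloxycyclopentadiene 19 (not isolated)
Conditions: TESOTf, Et3N, toluene, 0 °C; then 80 °C
Reagents that add atoms: triethylsilyl triflate, CC[Si](CC)(CC)OS(=O)(=O)C(F)(F)F
Why: Soft enolisation can only take a γ proton because C8 is quaternary, and of the equilibrating dienol ethers only cyclopentadiene 19 is s-cis; in the ensuing normal-demand intramolecular Diels–Alder reaction quaternary C8 blocks 1,5-H shifts, the polarity match of donor terminus C7 with acceptor carbon C6 chooses between the two diene termini, the four-atom tether reaches only the diene face it stands on and only with C12 exo (so C4, C6 and C7 follow from C8), and the E-alkene places the nitro group endo on C5.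

Step 14
Reactants: 20 nitro cycloadduct
Product: 22 endo amino alcohol (4R,5R,6R,7R,8S,9R,11R): as 20 but with C4–OH and endo C5–NH2, via amino triethylsilyl ether 21 (not isolated)
Conditions: Zn, AcOH/THF/H2O, rt to 40 °C
Reagents that add atoms: none
Why: Zinc–acid reduction of an aliphatic nitro group acts at nitrogen, so the endo C5–N bond is kept; the acidic medium excludes retro-Henry opening of the strained β-nitro alcohol system, and aqueous acetic acid then cleaves the labile TES ether while the two hindered TBS ethers should persist.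

Step 15
Reactants: 22 endo amino alcohol
Product: 24 bis-TBS ether of the target diol (5R,6S,7R,8R,9R,11R): 9,11-bis(TBS-oxy) tricyclic enone with the C5–C6–C7–C8 cyclobutane, via endo diazonium acetate 23 (not isolated)
Conditions: NaNO2, AcOH/H2O/THF, 0 °C
Reagents that add atoms: none
Why: Proposed new method: nitrosation of the primary amine gives the endo C5 diazonium ion 23, and as N2 leaves, the C4–C8 bond, the only σ bond close to anti-periplanar to C5–N (C4–C3 is gauche to it and the C2=C3 π bond lies on the same face as the leaving group), migrates to C5 while the C4 hydroxyl oxygen pushes and ends as the ketone, at once conjugated with C2=C3. The closest known reaction type is the semipinacol (Tiffeneau–Demjanov type) deamination of rigid vicinal amino alcohols, in which the ring bond anti to the diazonium group migrates and the ring contracts; new is the direction from a norbornenyl to the more strained bicyclo[3.1.1]heptenyl skeleton. The cyclobutane C5–C6–C7–C8 closes by a suprafacial 1,2-alkyl shift, that is by contraction of the five-membered ring C4–C5–C6–C7–C8 and not by an end-to-end cyclisation, and loss of N2 together with the new conjugated C=O should pay for the added strain and keep the transition state early. C5 is the only new stereocentre and is set by inversion, because C8 arrives on the exo face opposite to the departing N2; C8 migrates with retention and C6, C7, C9 and C11 are bystanders. The step needs migration of C8 instead of vinyl C3 and no capture of C5 by solvent: the endo C–N bond inherited from the E-nitroalkene secures the first, the C9 silyloxy group that roofs the exo face of C5 the second.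

Step 16
Reactants: 24 bis-TBS ether
Product: 25 target diol (5R,6S,7R,8R,9R,11R): 9,11-dihydroxy tricyclic enone
Conditions: HF·pyridine, THF, rt
Reagents that add atoms: none
Why: Fluoride-mediated global desilylation under mildly acidic conditions that a verbenone-type enone tolerates and that avoid strongly basic alkoxides.

Step 17
Reactants: 25 target diol and 26 isovaleryl chloride
Product: 27 CNP0192813.1 (5R,6S,7R,8R,9R,11R): the 9,11-bis(3-methylbutanoate)
Conditions: DMAP, pyridine, CH2Cl2, 0 to 40 °C
Reagents that add atoms: isovaleryl chloride (26), CC(C)CC(=O)Cl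
Why: DMAP-catalysed acylation esterifies both hindered secondary alcohols at oxygen, so no stereocentre is touched.

Compound list
1 | (S)-pantolactone | CC1(C)COC(=O)[C@H]1O | starting material
2 | (3S)-3-(TBS-oxy)-4,4-dimethyloxolan-2-one | CC1(C)COC(=O)[C@H]1O[Si](C)(C)C(C)(C)C | intermediate
3 | (3S)-3-(TBS-oxy)-4,4-dimethyloxolan-2-ol (anomers) | CC1(C)COC(O)[C@H]1O[Si](C)(C)C(C)(C)C | intermediate
4 | (3R)-3-(TBS-oxy)-5-methoxy-2,2-dimethylpent-4-en-1-ol (E/Z) | COC=C[C@@H](O[Si](C)(C)C(C)(C)C)C(C)(C)CO | intermediate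
5 | (3R)-3,5-bis(TBS-oxy)-1-methoxy-4,4-dimethylpent-1-ene (E/Z) | COC=C[C@@H](O[Si](C)(C)C(C)(C)C)C(C)(C)CO[Si](C)(C)C(C)(C)C | intermediate
6 | (3R)-3,5-bis(TBS-oxy)-4,4-dimethylpentanal | O=CC[C@@H](O[Si](C)(C)C(C)(C)C)C(C)(C)CO[Si](C)(C)C(C)(C)C | intermediate
7 | 3-methylcyclopent-2-en-1-one | CC1=CC(=O)CC1 | starting material
8 | lithium 4-methylcyclopenta-1,3-dien-2-olate (cross-conjugated enolate; not isolated) | [Li+].CC1=CC([O-])=CC1 | intermediate
9 | 1-methyl-3-(TMS-oxy)cyclopenta-1,3-diene | CC1=CC(O[Si](C)(C)C)=CC1 | intermediate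
10 | 5-[(1R,3R)-3,5-bis(TBS-oxy)-1-hydroxy-4,4-dimethylpentyl]-3-methylcyclopent-2-en-1-one (C8 epimers) | CC1=CC(=O)C(C1)[C@H](O)C[C@@H](O[Si](C)(C)C(C)(C)C)C(C)(C)CO[Si](C)(C)C(C)(C)C | intermediate
11 | dilithium alkoxide enolate of 10 (not isolated) | [Li+].[Li+].CC1=CC([O-])=C(C1)[C@H]([O-])C[C@@H](O[Si](C)(C)C(C)(C)C)C(C)(C)CO[Si](C)(C)C(C)(C)C | intermediate
12 | (5S)-5-[(1R,3R)-3,5-bis(TBS-oxy)-1-hydroxy-4,4-dimethylpentyl]-3,5-dimethylcyclopent-2-en-1-one | CC1=CC(=O)[C@@](C)(C1)[C@H](O)C[C@@H](O[Si](C)(C)C(C)(C)C)C(C)(C)CO[Si](C)(C)C(C)(C)C | intermediate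
13 | (5S)-5-[(1R,3R)-1,3,5-tris(TBS-oxy)-4,4-dimethylpentyl]-3,5-dimethylcyclopent-2-en-1-one | CC1=CC(=O)[C@@](C)(C1)[C@H](O[Si](C)(C)C(C)(C)C)C[C@@H](O[Si](C)(C)C(C)(C)C)C(C)(C)CO[Si](C)(C)C(C)(C)C | intermediate
14 | (5S)-5-[(1R,3R)-1,3-bis(TBS-oxy)-5-hydroxy-4,4-dimethylpentyl]-3,5-dimethylcyclopent-2-en-1-one | CC1=CC(=O)[C@@](C)(C1)[C@H](O[Si](C)(C)C(C)(C)C)C[C@@H](O[Si](C)(C)C(C)(C)C)C(C)(C)CO | intermediate
15 | (5S)-5-[(1R,3R)-1,3-bis(TBS-oxy)-4,4-dimethyl-5-oxopentyl]-3,5-dimethylcyclopent-2-en-1-one | CC1=CC(=O)[C@@](C)(C1)[C@H](O[Si](C)(C)C(C)(C)C)C[C@@H](O[Si](C)(C)C(C)(C)C)C(C)(C)C=O | intermediate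
16 | nitromethane | C[N+](=O)[O-] | starting material
17 | (5S)-5-[(1R,3R)-1,3-bis(TBS-oxy)-5-hydroxy-4,4-dimethyl-6-nitrohexyl]-3,5-dimethylcyclopent-2-en-1-one (C6 epimers; not isolated) | CC1=CC(=O)[C@@](C)(C1)[C@H](O[Si](C)(C)C(C)(C)C)C[C@@H](O[Si](C)(C)C(C)(C)C)C(C)(C)C(O)C[N+](=O)[O-] | intermediate
18 | (5S)-5-[(1R,3R,5E)-1,3-bis(TBS-oxy)-4,4-dimethyl-6-nitrohex-5-en-1-yl]-3,5-dimethylcyclopent-2-en-1-one | CC1=CC(=O)[C@@](C)(C1)[C@H](O[Si](C)(C)C(C)(C)C)C[C@@H](O[Si](C)(C)C(C)(C)C)C(C)(C)/C=C/[N+](=O)[O-] | intermediate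
19 | (5S)-1-(TES-oxy)-3,5-dimethyl-5-[(1R,3R,5E)-1,3-bis(TBS-oxy)-4,4-dimethyl-6-nitrohex-5-en-1-yl]cyclopenta-1,3-diene (not isolated) | CC1=C[C@](C)(C(O[Si](CC)(CC)CC)=C1)[C@H](O[Si](C)(C)C(C)(C)C)C[C@@H](O[Si](C)(C)C(C)(C)C)C(C)(C)/C=C/[N+](=O)[O-] | intermediate
20 | nitro cycloadduct: C4–OTES, endo C5–NO2, C12 exo on C6, C9 syn to C5–C6 | CC1=C[C@]2(O[Si](CC)(CC)CC)[C@H]([N+](=O)[O-])[C@@H]3[C@H]1[C@@]2(C)[C@H](O[Si](C)(C)C(C)(C)C)C[C@@H](O[Si](C)(C)C(C)(C)C)C3(C)C | intermediate
21 | amino triethylsilyl ether: as 20 with endo C5–NH2 (not isolated) | CC1=C[C@]2(O[Si](CC)(CC)CC)[C@H](N)[C@@H]3[C@H]1[C@@]2(C)[C@H](O[Si](C)(C)C(C)(C)C)C[C@@H](O[Si](C)(C)C(C)(C)C)C3(C)C | intermediate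
22 | endo amino alcohol: C4–OH, endo C5–NH2 (key-step precursor) | CC1=C[C@]2(O)[C@H](N)[C@@H]3[C@H]1[C@@]2(C)[C@H](O[Si](C)(C)C(C)(C)C)C[C@@H](O[Si](C)(C)C(C)(C)C)C3(C)C | intermediate
23 | endo C5 diazonium acetate (not isolated) | CC1=C[C@]2(O)[C@H]([N+]#N)[C@@H]3[C@H]1[C@@]2(C)[C@H](O[Si](C)(C)C(C)(C)C)C[C@@H](O[Si](C)(C)C(C)(C)C)C3(C)C.CC(=O)[O-] | intermediate
24 | bis-TBS ether of the target diol (key-step product) | CC1=CC(=O)[C@@H]2[C@@H]3[C@H]1[C@@]2(C)[C@H](O[Si](C)(C)C(C)(C)C)C[C@@H](O[Si](C)(C)C(C)(C)C)C3(C)C | intermediate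
25 | target diol (9,11-dihydroxy tricyclic enone) | CC1=CC(=O)[C@@H]2[C@@H]3[C@H]1[C@@]2(C)[C@H](O)C[C@@H](O)C3(C)C | intermediate
26 | isovaleryl chloride | CC(C)CC(=O)Cl | starting material
27 | CNP0192813.1 | CC1=CC(=O)[C@@H]2[C@@H]3[C@H]1[C@@]2(C)[C@H](OC(=O)CC(C)C)C[C@@H](OC(=O)CC(C)C)C3(C)C | target

Total step count: 17. Longest linear sequence: 16 (steps 1–5 and 7–17, from 1).

Steps most likely to fail

Step 15 (new method). N2 may be lost ahead of the shift. A free C5 cation could then let vinyl C3 migrate or be captured by acetate, and the C2=C3 alkene could be nitrosated in competition. The fallback sets out from 20 and comes back at 24, and runs the same bond change as a closed-shell anionic displacement of a sulfonate.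
- Aqueous TiCl3 in DME (reductive Nef reaction; the acidic medium also removes TES) converts 20 into the hydroxy ketone F1.
- Li in NH3/THF at −78 °C is a dissolving-metal reduction that has to bring only a proton to the roofed exo face. It favours the more stable endo alcohol, as camphor gives mainly borneol, and gives the endo diol F2.
- MsCl/Et3N sulfonylates the secondary alcohol selectively to the hydroxy mesylate F3.
- KOt-Bu in THF then triggers the base-induced semipinacol rearrangement of a 2-hydroxy sulfonate. This is a known reaction type, and here only the anti C4–C8 bond can displace the endo mesylate.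

Step 13. The nitroalkene may react as a heterodiene with the enol ether, or oligomerise under amine catalysis, faster than the hindered C6 terminus closes the seven-membered ring. The fallback sets out from 15 and comes back at 22. It uses a carbonyl-activated dienophile that a Lewis acid can switch on and brings in nitrogen afterwards with retention.
- Wittig olefination of 15 with Ph3P=CHCHO gives the E-enal F4.
- TESOTf/Et3N converts it into the silyloxycyclopentadiene F5, which should close at low temperature under Me2AlCl catalysis to the endo aldehyde F6 (same tether and E-alkene arguments).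
- Pinnick oxidation (NaClO2, NaH2PO4, 2-methylbut-2-ene) gives the endo acid F7.
- (PhO)2P(O)N3/Et3N gives the acyl azide F8, whose Curtius rearrangement in hot toluene leads with retention to the endo isocyanate F9.
- Aqueous HCl in THF hydrolyses the isocyanate and the TES ether.

Step 8. The second deprotonation may occur at a γ position (C7–H or the C2 methyl) instead of C8–H, which the neighbouring alkoxide deactivates, or the lithium aldolate may undergo retro-aldol cleavage on warming. The fallback sets out from 10, comes back at 13 and skips 12.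
- TBSOTf/2,6-lutidine first gives the tris-silyl ether F10.
- One equivalent of LiN(i-Pr)2 then removes the α′ proton as in any enone, and MeI alkylates the enolate.
- In this enolate A(1,3) strain turns C9–H towards O4 and the bulky silyloxy group shields one face, so attack anti to it leads to the same C8 configuration.
- Selectivity is expected to be lower than with the chelate, so the C8 epimers would be separated by chromatography.

Further compounds
F1 | step 15 | hydroxy ketone: C4–OH, C5=O norbornenone | CC1=C[C@]2(O)C(=O)[C@@H]3[C@H]1[C@@]2(C)[C@H](O[Si](C)(C)C(C)(C)C)C[C@@H](O[Si](C)(C)C(C)(C)C)C3(C)C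
F2 | step 15 | endo diol: C4–OH, endo C5–OH | CC1=C[C@]2(O)[C@H](O)[C@@H]3[C@H]1[C@@]2(C)[C@H](O[Si](C)(C)C(C)(C)C)C[C@@H](O[Si](C)(C)C(C)(C)C)C3(C)C
F3 | step 15 | hydroxy mesylate: C4–OH, endo C5–OMs | CC1=C[C@]2(O)[C@H](OS(C)(=O)=O)[C@@H]3[C@H]1[C@@]2(C)[C@H](O[Si](C)(C)C(C)(C)C)C[C@@H](O[Si](C)(C)C(C)(C)C)C3(C)C
F4 | step 13 | E-enal: as 18 with CHO in place of NO2 | CC1=CC(=O)[C@@](C)(C1)[C@H](O[Si](C)(C)C(C)(C)C)C[C@@H](O[Si](C)(C)C(C)(C)C)C(C)(C)/C=C/C=O
F5 | step 13 | silyloxycyclopentadiene: as 19 with CHO in place of NO2 | CC1=C[C@](C)(C(O[Si](CC)(CC)CC)=C1)[C@H](O[Si](C)(C)C(C)(C)C)C[C@@H](O[Si](C)(C)C(C)(C)C)C(C)(C)/C=C/C=O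
F6 | step 13 | endo aldehyde: as 20 with endo C5–CHO | CC1=C[C@]2(O[Si](CC)(CC)CC)[C@H](C=O)[C@@H]3[C@H]1[C@@]2(C)[C@H](O[Si](C)(C)C(C)(C)C)C[C@@H](O[Si](C)(C)C(C)(C)C)C3(C)C
F7 | step 13 | endo acid: as 20 with endo C5–CO2H | CC1=C[C@]2(O[Si](CC)(CC)CC)[C@H](C(=O)O)[C@@H]3[C@H]1[C@@]2(C)[C@H](O[Si](C)(C)C(C)(C)C)C[C@@H](O[Si](C)(C)C(C)(C)C)C3(C)C
F8 | step 13 | acyl azide: as 20 with endo C5–C(O)N3 | CC1=C[C@]2(O[Si](CC)(CC)CC)[C@H](C(=O)N=[N+]=[N-])[C@@H]3[C@H]1[C@@]2(C)[C@H](O[Si](C)(C)C(C)(C)C)C[C@@H](O[Si](C)(C)C(C)(C)C)C3(C)C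
F9 | step 13 | endo isocyanate: as 20 with endo C5–NCO | CC1=C[C@]2(O[Si](CC)(CC)CC)[C@H](N=C=O)[C@@H]3[C@H]1[C@@]2(C)[C@H](O[Si](C)(C)C(C)(C)C)C[C@@H](O[Si](C)(C)C(C)(C)C)C3(C)C
F10 | step 8 | tris-silyl ether: C9–O-TBS ether of 10 (C8 epimers) | CC1=CC(=O)C(C1)[C@H](O[Si](C)(C)C(C)(C)C)C[C@@H](O[Si](C)(C)C(C)(C)C)C(C)(C)CO[Si](C)(C)C(C)(C)C
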